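## Retrosynthetic overview

1. The acid is traced back to an enal. Its C4–C5 bond and both (E)-trisubstituted olefins are made in one operation by a tandem Claisen–Cope ([3,3] then [3,3]) rearrangement of an allyl dienyl ether, built from a prenyl-derived allylic alcohol and tiglaldehyde acetal.
2. The allylic alcohol comes from SeO2 oxidation of a prenyl-terminated bicyclic core. The dihydrofuran ring is closed by C-alkylation of a 4-silyloxycyclohexane-1,3-dione with a terminal epoxide, then cyclodehydration.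
3. Epoxy alcohol (ring C2 and the tertiary carbinol): C2 is bought as methyl (S)-glycidate; the carbinol is set by chelation-controlled Grignard addition to the derived epoxy methyl ketone.
4. Dione (C5): bought as methyl (R)-glycidate; copper-catalysed allylation, Wacker oxidation and intramolecular Claisen condensation build the carbocycle.
5. Ring order: cyclohexane-1,3-dione first, dihydrofuran second.

Assumption: both enantiomers of methyl glycidate, tiglaldehyde, 5-bromo-2-methylpent-2-ene and the common Grignard solutions are taken as commercial.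

## Route

Step 1
Reactants: 1 methyl (2S)-oxirane-2-carboxylate
Product: 2 (2S)-N-methoxy-N-methyloxirane-2-carboxamide
Conditions: MeNHOMe·HCl (1.5 equiv), n-BuLi (3.0 equiv), THF, −78 °C; then 1, −78 °C; aq. NH4Cl
Reagents that add atoms: N,O-dimethylhydroxylamine hydrochloride, CNOC.Cl
Why: Weinreb amide formation by aminolysis of the activated ester with MeN(OMe)Li is faster at −78 °C than oxirane opening and leaves the stereocentre untouched.

Step 2
Reactants: 2 (2S)-N-methoxy-N-methyloxirane-2-carboxamide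
Product: 3 1-[(2S)-oxiran-2-yl]ethan-1-one
Conditions: MeMgBr (1.2 equiv), THF, −78 to −20 °C; aq. NH4Cl
Reagents that add atoms: methylmagnesium bromide, C[Mg]Br
Why: Weinreb ketone synthesis, in which the chelated tetrahedral intermediate stops at the ketone stage and the oxirane carbon is not enolised, so C2 keeps its configuration.

Step 3
Reactants: 3 1-[(2S)-oxiran-2-yl]ethan-1-one
Product: 4 (2S)-6-methyl-2-[(2S)-oxiran-2-yl]hept-5-en-2-ol
Conditions: (4-methylpent-3-en-1-yl)MgBr (1.3 equiv, prepared beforehand in the same flask from 5-bromo-2-methylpent-2-ene and Mg turnings in Et2O); then 3, Et2O, −78 °C; aq. NH4Cl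
Reagents that add atoms: (4-methylpent-3-en-1-yl)magnesium bromide, CC(C)=CCC[Mg]Br (made in the flask); 5-bromo-2-methylpent-2-ene, CC(C)=CCCBr (its precursor)
Why: Cram-chelate Grignard addition, in which magnesium bridges the carbonyl and oxirane oxygens and the nucleophile enters anti to the oxirane CH2, so the bought C2 centre sets the (S)-carbinol.

Step 4
Reactants: 5 methyl (2R)-oxirane-2-carboxylate
Product: 6 methyl (2R)-2-hydroxyhex-5-enoate
Conditions: allylMgBr (1.2 equiv, slow addition), CuI (10 mol%), THF, −78 to −40 °C; aq. NH4Cl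
Reagents that add atoms: allylmagnesium bromide, C=CC[Mg]Br
Why: CuI-catalysed opening of the oxirane by the Grignard reagent occurs at the terminal CH2 and outruns ester addition at low temperature, so the C–O stereocentre is not involved and stays (R).

Step 5
Reactants: 6 methyl (2R)-2-hydroxyhex-5-enoate
Product: 7 methyl (2R)-2-[(tert-butyldimethylsilyl)oxy]hex-5-enoate
Conditions: TBSCl, imidazole, DMF, rt
Reagents that add atoms: tert-butyldimethylsilyl chloride, CC(C)(C)[Si](C)(C)Cl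
Why: Standard silylation protects the secondary alcohol as a TBS ether that survives enolate, oxidative and thermal steps.

Step 6
Reactants: 7 methyl (2R)-2-[(tert-butyldimethylsilyl)oxy]hex-5-enoate
Product: 8 methyl (2R)-2-[(tert-butyldimethylsilyl)oxy]-5-oxohexanoate
Conditions: PdCl2 (10 mol%), CuCl, O2 (1 atm), DMF–H2O 7:1, rt
Reagents that add atoms: water, O
Why: Tsuji–Wacker oxidation converts the terminal alkene into the methyl ketone with Markovnikov selectivity; the remote silyloxy ester is unaffected.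

Step 7
Reactants: 8 methyl (2R)-2-[(tert-butyldimethylsilyl)oxy]-5-oxohexanoate
Product: 9 (4R)-4-[(tert-butyldimethylsilyl)oxy]cyclohexane-1,3-dione
Conditions: LiN(SiMe3)2 (1.1 equiv), THF, −78 °C to rt; 1 M HCl to pH 4
Reagents that add atoms: none
Why: Intramolecular Claisen (Dieckmann-type) condensation of the kinetic methyl-ketone enolate onto the ester closes the six-membered ring; a single equivalent of LiN(SiMe3)2 avoids enolising the silyloxy ester, and the product rests as its enolate, so C4 is not epimerised.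

Step 8
Reactants: 9 (4R)-4-[(tert-butyldimethylsilyl)oxy]cyclohexane-1,3-dione; 4 (2S)-6-methyl-2-[(2S)-oxiran-2-yl]hept-5-en-2-ol
Product: 11 (2S,5R)-5-[(tert-butyldimethylsilyl)oxy]-2-[(2S)-2-hydroxy-6-methylhept-5-en-2-yl]-3,5,6,7-tetrahydro-1-benzofuran-4(2H)-one, via diol dione 10 (not isolated)
Conditions: K2CO3 (0.3 equiv), H2O–i-PrOH 1:1, 60 °C; then PPTS (cat.), toluene, 4 Å MS, 70 °C
Reagents that add atoms: none
Why: C-alkylation of the dione enolate at the epoxide CH2 (SN2, C2–O bond untouched) followed by acid-catalysed cyclodehydration; the less hindered secondary hydroxyl closes the five-membered ring onto the carbonyl remote from the silyloxy group, the usual preference of 4-substituted cyclohexane-1,3-diones.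

Step 9
Reactants: 11 (2S,5R)-5-[(tert-butyldimethylsilyl)oxy]-2-[(2S)-2-hydroxy-6-methylhept-5-en-2-yl]-3,5,6,7-tetrahydro-1-benzofuran-4(2H)-one
Product: 12 (2S,5R)-5-[(tert-butyldimethylsilyl)oxy]-2-[(2S,5E)-2,7-dihydroxy-6-methylhept-5-en-2-yl]-3,5,6,7-tetrahydro-1-benzofuran-4(2H)-one
Conditions: SeO2 (0.3 equiv), t-BuOOH (3 equiv), salicylic acid (0.1 equiv), CH2Cl2, 0 °C to rt
Reagents that add atoms: selenium dioxide, O=[Se]=O (oxygen carrier); tert-butyl hydroperoxide, CC(C)(C)OO (terminal oxidant)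
Why: Sharpless–Umbreit allylic oxidation (ene reaction then [2,3] shift) hydroxylates only the (E)-methyl of the isolated trisubstituted olefin; the push-pull enol ether double bond is inert.

Step 10
Reactants: 13 (2E)-2-methylbut-2-enal
Product: 14 (2E)-1,1-diethoxy-2-methylbut-2-ene
Conditions: HC(OEt)3, EtOH, NH4NO3 (cat.), rt
Reagents that add atoms: triethyl orthoformate, CCOC(OCC)OCC
Why: Orthoformate-driven acetalisation of the enal gives the acetal needed to form a dienyl ether.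

Step 11
Reactants: 12 (2S,5R)-5-[(tert-butyldimethylsilyl)oxy]-2-[(2S,5E)-2,7-dihydroxy-6-methylhept-5-en-2-yl]-3,5,6,7-tetrahydro-1-benzofuran-4(2H)-one; 14 (2E)-1,1-diethoxy-2-methylbut-2-ene
Product: 17 (2E,6E,10S)-10-[(2S,5R)-5-[(tert-butyldimethylsilyl)oxy]-4-oxo-2,3,4,5,6,7-hexahydro-1-benzofuran-2-yl]-10-hydroxy-2,6-dimethylundeca-2,6-dienal, via dienyl ether 15 (not isolated), via Claisen aldehyde 16 (not isolated)
Conditions: 14 (5 equiv), 2,4-dinitrophenol (5 mol%), xylene, 135 °C, EtOH distilled off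
Reagents that add atoms: none
Why: Acetal exchange and loss of ethanol give the allyl dienyl ether, which undergoes a tandem Claisen–Cope rearrangement (two [3,3] shifts through chair transition states); this forms the C4–C5 bond and delivers the conjugated (E)-enal and the (E)-C6=C7 olefin without touching any stereocentre.

Step 12
Reactants: 17 (2E,6E,10S)-10-[(2S,5R)-5-[(tert-butyldimethylsilyl)oxy]-4-oxo-2,3,4,5,6,7-hexahydro-1-benzofuran-2-yl]-10-hydroxy-2,6-dimethylundeca-2,6-dienal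
Product: 18 (2E,6E,10S)-10-[(2S,5R)-5-[(tert-butyldimethylsilyl)oxy]-4-oxo-2,3,4,5,6,7-hexahydro-1-benzofuran-2-yl]-10-hydroxy-2,6-dimethylundeca-2,6-dienoic acid
Conditions: NaClO2, NaH2PO4, 2-methylbut-2-ene, t-BuOH–H2O, 0 °C to rt
Reagents that add atoms: sodium chlorite, [Na+].[O-]Cl=O
Why: Pinnick oxidation converts the enal into the acid without olefin isomerisation, the scavenger protecting the electron-rich double bonds from HOCl.

Step 13
Reactants: 18 (2E,6E,10S)-10-[(2S,5R)-5-[(tert-butyldimethylsilyl)oxy]-4-oxo-2,3,4,5,6,7-hexahydro-1-benzofuran-2-yl]-10-hydroxy-2,6-dimethylundeca-2,6-dienoic acid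
Product: 19 (2E,6E,10S)-10-hydroxy-10-[(2S,5R)-5-hydroxy-4-oxo-2,3,4,5,6,7-hexahydro-1-benzofuran-2-yl]-2,6-dimethylundeca-2,6-dienoic acid
Conditions: HF·pyridine, THF–pyridine, 0 °C to rt
Reagents that add atoms: none
Why: Buffered fluoride desilylation frees the secondary alcohol under non-basic conditions, so the hydroxy-ketone centre is not epimerised.

## Compound list

1 | methyl (2S)-oxirane-2-carboxylate (methyl (S)-glycidate) | COC(=O)[C@@H]1CO1 | starting material
2 | (2S)-N-methoxy-N-methyloxirane-2-carboxamide | CON(C)C(=O)[C@@H]1CO1 | intermediate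
3 | 1-[(2S)-oxiran-2-yl]ethan-1-one | CC(=O)[C@@H]1CO1 | intermediate
4 | (2S)-6-methyl-2-[(2S)-oxiran-2-yl]hept-5-en-2-ol | CC(C)=CCC[C@](C)(O)[C@@H]1CO1 | intermediate
5 | methyl (2R)-oxirane-2-carboxylate (methyl (R)-glycidate) | COC(=O)[C@H]1CO1 | starting material
6 | methyl (2R)-2-hydroxyhex-5-enoate | C=CCC[C@@H](O)C(=O)OC | intermediate
7 | methyl (2R)-2-[(tert-butyldimethylsilyl)oxy]hex-5-enoate | C=CCC[C@@H](O[Si](C)(C)C(C)(C)C)C(=O)OC | intermediate
8 | methyl (2R)-2-[(tert-butyldimethylsilyl)oxy]-5-oxohexanoate | CC(=O)CC[C@@H](O[Si](C)(C)C(C)(C)C)C(=O)OC | intermediate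
9 | (4R)-4-[(tert-butyldimethylsilyl)oxy]cyclohexane-1,3-dione | O=C1CC[C@@H](O[Si](C)(C)C(C)(C)C)C(=O)C1 | intermediate
10 | (4R)-4-[(tert-butyldimethylsilyl)oxy]-2-[(2S,3S)-2,3-dihydroxy-3,7-dimethyloct-6-en-1-yl]cyclohexane-1,3-dione | CC(C)=CCC[C@](C)(O)[C@@H](O)CC1C(=O)CC[C@@H](O[Si](C)(C)C(C)(C)C)C1=O | intermediate (not isolated)
11 | (2S,5R)-5-[(tert-butyldimethylsilyl)oxy]-2-[(2S)-2-hydroxy-6-methylhept-5-en-2-yl]-3,5,6,7-tetrahydro-1-benzofuran-4(2H)-one | CC(C)=CCC[C@](C)(O)[C@@H]1CC2=C(CC[C@@H](O[Si](C)(C)C(C)(C)C)C2=O)O1 | intermediate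
12 | (2S,5R)-5-[(tert-butyldimethylsilyl)oxy]-2-[(2S,5E)-2,7-dihydroxy-6-methylhept-5-en-2-yl]-3,5,6,7-tetrahydro-1-benzofuran-4(2H)-one | C/C(=C\CC[C@](C)(O)[C@@H]1CC2=C(CC[C@@H](O[Si](C)(C)C(C)(C)C)C2=O)O1)CO | intermediate
13 | (2E)-2-methylbut-2-enal (tiglaldehyde) | C/C=C(\C)C=O | starting material
14 | (2E)-1,1-diethoxy-2-methylbut-2-ene | C/C=C(\C)C(OCC)OCC | intermediate
15 | (2S,5R)-5-[(tert-butyldimethylsilyl)oxy]-2-{(2S,5E)-2-hydroxy-6-methyl-7-[(2-methylbuta-1,3-dien-1-yl)oxy]hept-5-en-2-yl}-3,5,6,7-tetrahydro-1-benzofuran-4(2H)-one (enol ether geometry not defined) | C=CC(C)=COC/C(C)=C/CC[C@](C)(O)[C@@H]1CC2=C(CC[C@@H](O[Si](C)(C)C(C)(C)C)C2=O)O1 | intermediate (not isolated)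
16 | 2-ethenyl-3-{(3S)-3-hydroxy-3-[(2S,5R)-5-[(tert-butyldimethylsilyl)oxy]-4-oxo-2,3,4,5,6,7-hexahydro-1-benzofuran-2-yl]butyl}-2,4-dimethylpent-4-enal (mixture at C2 and C3 of the pentenal) | C=CC(C)(C=O)C(CC[C@](C)(O)[C@@H]1CC2=C(CC[C@@H](O[Si](C)(C)C(C)(C)C)C2=O)O1)C(C)=C | intermediate (not isolated)
17 | (2E,6E,10S)-10-[(2S,5R)-5-[(tert-butyldimethylsilyl)oxy]-4-oxo-2,3,4,5,6,7-hexahydro-1-benzofuran-2-yl]-10-hydroxy-2,6-dimethylundeca-2,6-dienal | C/C(=C\CC[C@](C)(O)[C@@H]1CC2=C(CC[C@@H](O[Si](C)(C)C(C)(C)C)C2=O)O1)CC/C=C(\C)C=O | intermediate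
18 | (2E,6E,10S)-10-[(2S,5R)-5-[(tert-butyldimethylsilyl)oxy]-4-oxo-2,3,4,5,6,7-hexahydro-1-benzofuran-2-yl]-10-hydroxy-2,6-dimethylundeca-2,6-dienoic acid | C/C(=C\CC[C@](C)(O)[C@@H]1CC2=C(CC[C@@H](O[Si](C)(C)C(C)(C)C)C2=O)O1)CC/C=C(\C)C(=O)O | intermediate
19 | (2E,6E,10S)-10-hydroxy-10-[(2S,5R)-5-hydroxy-4-oxo-2,3,4,5,6,7-hexahydro-1-benzofuran-2-yl]-2,6-dimethylundeca-2,6-dienoic acid | C/C(=C\CC[C@](C)(O)[C@@H]1CC2=C(CC[C@@H](O)C2=O)O1)CC/C=C(\C)C(=O)O | target

## Step count and risks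

Total steps: 13. Longest linear sequence: 9 (steps 4, 5, 6, 7, 8, 9, 11, 12, 13, from 5).

Steps most likely to fail:

**Step 3** (diastereoselectivity of the Grignard addition to the epoxy ketone, and survival of the oxirane). The fallback sets out from 2 and comes back at 4; it moves the chelation-controlled addition onto an acetonide and builds the oxirane afterwards. Acetone and BF3·OEt2 convert the oxirane of 2 into (4S)-N-methoxy-N,2,2-trimethyl-1,3-dioxolane-4-carboxamide F1. MeMgBr gives 1-[(4S)-2,2-dimethyl-1,3-dioxolan-4-yl]ethan-1-one F2. The same homoprenyl Grignard reagent adds under Cram-chelate control to give (2S)-2-[(4S)-2,2-dimethyl-1,3-dioxolan-4-yl]-6-methylhept-5-en-2-ol F3. Aqueous acetic acid releases (2S,3S)-3,7-dimethyloct-6-ene-1,2,3-triol F4. TsCl, Et3N and catalytic Bu2SnO sulfonylate only the primary hydroxyl to give (2S,3S)-2,3-dihydroxy-3,7-dimethyloct-6-en-1-yl 4-methylbenzenesulfonate F5. K2CO3 in MeOH then closes the oxirane 4 with retention at C2.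

**Step 8** (O- versus C-alkylation of the dione by the epoxide, and the regiochemistry of ring closure). The fallback sets out from 9 and comes back at 11; it masks the dione so that only carbon can be alkylated. Condensation of 9 with 1,1-dimethylhydrazine at the less hindered carbonyl gives (6R)-6-[(tert-butyldimethylsilyl)oxy]-3-(2,2-dimethylhydrazinyl)cyclohex-2-en-1-one F6. Epoxide 4 is capped with TMSCl and imidazole as trimethyl{[(2S)-6-methyl-2-[(2S)-oxiran-2-yl]hept-5-en-2-yl]oxy}silane F7. F6, deprotonated with KH in THF, opens F7 at CH2 through carbon to give (6R)-6-[(tert-butyldimethylsilyl)oxy]-3-(2,2-dimethylhydrazinyl)-2-{(2S,3S)-2-hydroxy-3,7-dimethyl-3-[(trimethylsilyl)oxy]oct-6-en-1-yl}cyclohex-2-en-1-one F8. Aqueous oxalic acid in THF removes the hydrazine and the TMS group; the freed hydroxy dione 10 closes to 11 with PPTS as in step 8.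

**Step 11** (thermal, acid-catalysed tandem rearrangement on the advanced intermediate; E/Z purity). The fallback sets out from 12 and comes back at 17; it replaces the rearrangement by allyl–allyl coupling and cross-metathesis. CBr4 and PPh3 give (2S,5R)-2-[(2S,5E)-7-bromo-2-hydroxy-6-methylhept-5-en-2-yl]-5-[(tert-butyldimethylsilyl)oxy]-3,5,6,7-tetrahydro-1-benzofuran-4(2H)-one F9. Stille coupling with allyltributylstannane and Pd(PPh3)4 gives (2S,5R)-5-[(tert-butyldimethylsilyl)oxy]-2-[(2S,5E)-2-hydroxy-6-methyldeca-5,9-dien-2-yl]-3,5,6,7-tetrahydro-1-benzofuran-4(2H)-one F10. Cross-metathesis of the terminal alkene with methacrolein, using the second-generation Hoveyda–Grubbs catalyst RuCl2(H2IMes)(=CH-2-(i-PrO)C6H4) in CH2Cl2 at 40 °C, gives the (E)-enal 17.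

Further compounds
F1 | step 3 | (4S)-N-methoxy-N,2,2-trimethyl-1,3-dioxolane-4-carboxamide | CON(C)C(=O)[C@@H]1COC(C)(C)O1
F2 | step 3 | 1-[(4S)-2,2-dimethyl-1,3-dioxolan-4-yl]ethan-1-one | CC(=O)[C@@H]1COC(C)(C)O1
F3 | step 3 | (2S)-2-[(4S)-2,2-dimethyl-1,3-dioxolan-4-yl]-6-methylhept-5-en-2-ol | CC(C)=CCC[C@](C)(O)[C@@H]1COC(C)(C)O1
F4 | step 3 | (2S,3S)-3,7-dimethyloct-6-ene-1,2,3-triol | CC(C)=CCC[C@](C)(O)[C@@H](O)CO
F5 | step 3 | (2S,3S)-2,3-dihydroxy-3,7-dimethyloct-6-en-1-yl 4-methylbenzenesulfonate | CC(C)=CCC[C@](C)(O)[C@@H](O)COS(=O)(=O)c1ccc(C)cc1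
F6 | step 8 | (6R)-6-[(tert-butyldimethylsilyl)oxy]-3-(2,2-dimethylhydrazinyl)cyclohex-2-en-1-one | CN(C)NC1=CC(=O)[C@H](O[Si](C)(C)C(C)(C)C)CC1
F7 | step 8 | trimethyl{[(2S)-6-methyl-2-[(2S)-oxiran-2-yl]hept-5-en-2-yl]oxy}silane | CC(C)=CCC[C@](C)(O[Si](C)(C)C)[C@@H]1CO1
F8 | step 8 | (6R)-6-[(tert-butyldimethylsilyl)oxy]-3-(2,2-dimethylhydrazinyl)-2-{(2S,3S)-2-hydroxy-3,7-dimethyl-3-[(trimethylsilyl)oxy]oct-6-en-1-yl}cyclohex-2-en-1-one | CC(C)=CCC[C@](C)(O[Si](C)(C)C)[C@@H](O)CC1=C(NN(C)C)CC[C@@H](O[Si](C)(C)C(C)(C)C)C1=O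
F9 | step 11 | (2S,5R)-2-[(2S,5E)-7-bromo-2-hydroxy-6-methylhept-5-en-2-yl]-5-[(tert-butyldimethylsilyl)oxy]-3,5,6,7-tetrahydro-1-benzofuran-4(2H)-one | C/C(=C\CC[C@](C)(O)[C@@H]1CC2=C(CC[C@@H](O[Si](C)(C)C(C)(C)C)C2=O)O1)CBr
F10 | step 11 | (2S,5R)-5-[(tert-butyldimethylsilyl)oxy]-2-[(2S,5E)-2-hydroxy-6-methyldeca-5,9-dien-2-yl]-3,5,6,7-tetrahydro-1-benzofuran-4(2H)-one | C/C(=C\CC[C@](C)(O)[C@@H]1CC2=C(CC[C@@H](O[Si](C)(C)C(C)(C)C)C2=O)O1)CCC=C
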